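## Retrosynthetic overview

- The plan rests on ring B. C1' carries chain carbon C7, and C3', C4' and C5' carry three adjacent oxygens of which only the C5' oxygen is methylated (C3'–OH, C4'–OH, C5'–OMe). Ring B is therefore grown as a 2-benzyloxycyclohexane-1,3-dione, in which the middle oxygen is already different from its two neighbours, and no pyrogallol has to be protected selectively.
- Late stage: target ⇐ hydrogenolysis of three benzyl ethers ⇐ hydrolysis of the C3 dioxolane ⇐ dehydrogenation of a 2-benzyloxy-3-methoxycyclohexenone ⇐ O-methylation and decarboxylation of the annulation product.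
- Key disconnection: C1'–C2' (Michael addition) and C3'–C4' (Claisen closure) between an (E)-enone ending in a benzyloxymethyl ketone and dimethyl malonate. Ring B is the only ring the route forms; ring A is bought with the arylpropanoic acid.
- The enone comes from cross-metathesis of a terminal alkene with 1-(benzyloxy)but-3-en-2-one. The alkene comes from C3–C4 bond formation between the lithiated dithiane of the ring A propanal and (R)-1,2-epoxy-5-hexene, which supplies C5 with the R configuration.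

Key step: step 10

Remark: chain carbons are numbered C1–C7 from ring A and ring B carbons C1'–C6'; the ring B sp3 centres of 14–21 should arise as mixtures and are drawn without configuration, and the 1,3-diones 15–17 are drawn as keto tautomers although they should be largely enolised.

## Route

Step 1
Reactants: 1 3-(4-hydroxy-3-methoxyphenyl)propanoic acid
Product: 2 benzyl 3-(4-benzyloxy-3-methoxyphenyl)propanoate
Conditions: BnBr (2.3 equiv), K2CO3, DMF, 60 °C
Reagents that add atoms: benzyl bromide, BrCc1ccccc1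
Why: Phenoxide and carboxylate are both alkylated by SN2 displacement (Williamson etherification and carboxylate O-alkylation) in one operation, which protects the ring A phenol and gives an ester ready for partial reduction.

Step 2
Reactants: 2 benzyl 3-(4-benzyloxy-3-methoxyphenyl)propanoate
Product: 3 3-(4-benzyloxy-3-methoxyphenyl)propanal
Conditions: i-Bu2AlH (1.1 equiv), CH2Cl2, –78 °C; MeOH, then aq. potassium sodium tartrate
Reagents that add atoms: none
Why: Partial reduction of an ester with i-Bu2AlH, in which the tetrahedral aluminium hemiacetal is stable at –78 °C and releases the aldehyde only on work-up.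

Step 3
Reactants: 3 3-(4-benzyloxy-3-methoxyphenyl)propanal
Product: 4 2-[2-(4-benzyloxy-3-methoxyphenyl)ethyl]-1,3-dithiane
Conditions: HS(CH2)3SH, BF3·OEt2 (0.2 equiv), CH2Cl2, 0 °C
Reagents that add atoms: propane-1,3-dithiol, SCCCS
Why: Lewis acid-catalysed dithioacetalisation of an unhindered aldehyde, run cold with a substoichiometric amount of BF3·OEt2 so that the aryl benzyl ether is not cleaved.

Step 4
Reactants: 4 2-[2-(4-benzyloxy-3-methoxyphenyl)ethyl]-1,3-dithiane; 5 (R)-1,2-epoxy-5-hexene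
Product: 6 (2R)-1-{2-[2-(4-benzyloxy-3-methoxyphenyl)ethyl]-1,3-dithian-2-yl}hex-5-en-2-ol
Conditions: n-BuLi, THF, –25 °C; then 5, DMPU, –25 → 0 °C; H2O
Reagents that add atoms: none
Why: Corey–Seebach umpolung, in which the 2-lithio-1,3-dithiane opens the terminal epoxide by SN2 attack at its CH2 carbon (new C3–C4 bond), so the C–O bond of the stereocentre is never broken and C5 keeps the R configuration bought with 5.

Step 5
Reactants: 6 (2R)-1-{2-[2-(4-benzyloxy-3-methoxyphenyl)ethyl]-1,3-dithian-2-yl}hex-5-en-2-ol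
Product: 7 (R)-2-[2-(benzyloxy)hex-5-en-1-yl]-2-[2-(4-benzyloxy-3-methoxyphenyl)ethyl]-1,3-dithiane
Conditions: NaH, BnBr, n-Bu4NI (cat.), THF/DMF, 0 °C → rt
Reagents that add atoms: benzyl bromide, BrCc1ccccc1
Why: Williamson ether synthesis on the secondary alkoxide, which is far more nucleophilic than the thioacetal sulfurs and does not involve the C5–O bond.

Step 6
Reactants: 7 (R)-2-[2-(benzyloxy)hex-5-en-1-yl]-2-[2-(4-benzyloxy-3-methoxyphenyl)ethyl]-1,3-dithiane
Product: 8 (R)-2-[2-(benzyloxy)hex-5-en-1-yl]-2-[2-(4-benzyloxy-3-methoxyphenyl)ethyl]-1,3-dioxolane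
Conditions: PhI(OCOCF3)2 (1.5 equiv), HOCH2CH2OH (10 equiv), MeCN, 0 °C → rt; aq. NaHCO3
Reagents that add atoms: ethylene glycol, OCCO
Why: Oxidative dethioacetalisation with a trivalent iodine reagent run in the presence of a diol, in which S-activation and C–S ionisation give a thionium ion that the glycol traps twice to close the dioxolane; this removes sulfur before the ruthenium and palladium steps and leaves C3 masked in a base-stable form.

Step 7
Reactants: 9 benzyloxyacetyl chloride
Product: 10 2-(benzyloxy)-N-methoxy-N-methylacetamide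
Conditions: MeNH(OMe)·HCl, K2CO3, EtOAc/H2O, 0 °C
Reagents that add atoms: N,O-dimethylhydroxylamine hydrochloride, CNOC.Cl
Why: Schotten–Baumann acylation of the amine by the acid chloride gives the Weinreb amide.

Step 8
Reactants: 10 2-(benzyloxy)-N-methoxy-N-methylacetamide
Product: 11 1-(benzyloxy)but-3-en-2-one
Conditions: CH2=CHMgBr, THF, –78 → 0 °C; poured into cold 1 M HCl
Reagents that add atoms: vinylmagnesium bromide, C=C[Mg]Br
Why: Weinreb ketone synthesis, in which the chelated tetrahedral intermediate prevents a second addition and the inverse acidic quench keeps the liberated amine protonated so that it cannot add to the vinyl ketone.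

Step 9
Reactants: 8 (R)-2-[2-(benzyloxy)hex-5-en-1-yl]-2-[2-(4-benzyloxy-3-methoxyphenyl)ethyl]-1,3-dioxolane; 11 1-(benzyloxy)but-3-en-2-one
Product: 12 (3E,7R)-1,7-bis(benzyloxy)-8-{2-[2-(4-benzyloxy-3-methoxyphenyl)ethyl]-1,3-dioxolan-2-yl}oct-3-en-2-one
Conditions: second-generation Hoveyda–Grubbs catalyst [RuCl2(H2IMes)(=CH–C6H4-2-O-i-Pr)] (5 mol%), 11 (3 equiv), CH2Cl2, 40 °C
Reagents that add atoms: none
Why: Olefin cross-metathesis between an unhindered terminal alkene and an electron-poor vinyl ketone, which homodimerises slowly, should give the conjugated E-enone under thermodynamic control with loss of ethylene.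

Step 10
Reactants: 12 (3E,7R)-1,7-bis(benzyloxy)-8-{2-[2-(4-benzyloxy-3-methoxyphenyl)ethyl]-1,3-dioxolan-2-yl}oct-3-en-2-one; 13 dimethyl malonate
Product: 15 methyl 3-(benzyloxy)-6-[(3R)-3-(benzyloxy)-4-{2-[2-(4-benzyloxy-3-methoxyphenyl)ethyl]-1,3-dioxolan-2-yl}butyl]-2,4-dioxocyclohexane-1-carboxylate, via Michael adduct 14 (not isolated)
Conditions: 13 (2 equiv) premixed with NaOMe (2.2 equiv), MeOH, 0 °C → 65 °C; then AcOH, 0 °C
Reagents that add atoms: none
Why: Methoxide converts 13 into its sodium enolate, which adds in a Michael reaction to the enone β-carbon of 12 (future C1', new bond C1'–C2') to give 14; proton transfer then places the enolate on the benzyloxy-bearing carbon (future C4'), which attacks one ester carbonyl (future C3') in an intramolecular Claisen (Dieckmann-type) condensation with loss of methoxide. The closest known reaction is the malonate–enone annulation that delivers dimedone and other 5-substituted cyclohexane-1,3-diones, here run on an enone whose α' carbon carries an ether oxygen. The one ring closed, ring B as a cyclohexane-1,3-dione, forms by a 6-(enolendo)-exo-trig attack of the ketone enolate on the ester. No stereocentre of the target is made: the ring sp3 centres C1', C2' and C4' arise uncontrolled and are all erased by decarboxylation and aromatisation, while C5 is an ether carbon with no acidic neighbour and cannot epimerise. The selectivity required is closure through C4' and not through the C6' methylene, and the substrate secures it because only the C4' enolate reaches an ester through a six-membered transition state (the C6' enolate would have to form a cyclobutanone) and because the product is withdrawn as its stabilised dione enolate. β-Elimination of the C5 benzyloxy group is excluded by the dioxolane at C3, and the excess of premixed malonate enolate should keep the enone from condensing with itself.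

Step 11
Reactants: 15 methyl 3-(benzyloxy)-6-[(3R)-3-(benzyloxy)-4-{2-[2-(4-benzyloxy-3-methoxyphenyl)ethyl]-1,3-dioxolan-2-yl}butyl]-2,4-dioxocyclohexane-1-carboxylate
Product: 17 2-(benzyloxy)-5-[(3R)-3-(benzyloxy)-4-{2-[2-(4-benzyloxy-3-methoxyphenyl)ethyl]-1,3-dioxolan-2-yl}butyl]cyclohexane-1,3-dione, via keto acid 16 (not isolated)
Conditions: NaOH, MeOH/H2O, 65 °C; 0 °C, 1 M HCl to pH 5, EtOAc; organic phase 45 °C
Reagents that add atoms: none
Why: Saponification gives the β-keto acid 16 (the dione survives hot hydroxide as its enolate), and the free acid loses CO2 through the usual cyclic transition state on gentle warming; acidifying only to pH 5 and decarboxylating in the organic phase should spare the dioxolane.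

Step 12
Reactants: 17 2-(benzyloxy)-5-[(3R)-3-(benzyloxy)-4-{2-[2-(4-benzyloxy-3-methoxyphenyl)ethyl]-1,3-dioxolan-2-yl}butyl]cyclohexane-1,3-dione
Product: 18 2-(benzyloxy)-5-[(3R)-3-(benzyloxy)-4-{2-[2-(4-benzyloxy-3-methoxyphenyl)ethyl]-1,3-dioxolan-2-yl}butyl]-3-methoxycyclohex-2-en-1-one
Conditions: Me2SO4, K2CO3, acetone, 56 °C
Reagents that add atoms: dimethyl sulfate, COS(=O)(=O)OC
Why: O-Alkylation of the enolised 1,3-dione (a vinylogous acid) by a hard electrophile gives the vinylogous ester; because ring B of 17 has a local mirror plane through C1' and C4', either carbonyl gives the same constitution, and the oxygen that is methylated becomes the C5' oxygen.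

Step 13
Reactants: 18 2-(benzyloxy)-5-[(3R)-3-(benzyloxy)-4-{2-[2-(4-benzyloxy-3-methoxyphenyl)ethyl]-1,3-dioxolan-2-yl}butyl]-3-methoxycyclohex-2-en-1-one
Product: 22 2-(benzyloxy)-5-[(3R)-3-(benzyloxy)-4-{2-[2-(4-benzyloxy-3-methoxyphenyl)ethyl]-1,3-dioxolan-2-yl}butyl]-3-methoxyphenol, via selenide 19 (not isolated), via selenoxide 20 (not isolated), via dienone 21 (not isolated)
Conditions: LiN(i-Pr)2, THF, –78 °C; PhSeCl, –78 °C; crude in CH2Cl2, mCPBA (1.05 equiv), –78 °C; i-Pr2NH, → rt
Reagents that add atoms: none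
Why: Kinetic α'-deprotonation of the vinylogous ester at C2', selenenylation, oxidation at selenium and selenoxide syn-elimination across C1'–C2' give the cross-conjugated dienone 21, which tautomerises to the phenol, so that the last ring sp3 centre disappears and both diastereomers of 18 converge.

Step 14
Reactants: 22 2-(benzyloxy)-5-[(3R)-3-(benzyloxy)-4-{2-[2-(4-benzyloxy-3-methoxyphenyl)ethyl]-1,3-dioxolan-2-yl}butyl]-3-methoxyphenol
Product: 23 (5R)-5-(benzyloxy)-7-[4-(benzyloxy)-3-hydroxy-5-methoxyphenyl]-1-[4-(benzyloxy)-3-methoxyphenyl]heptan-3-one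
Conditions: 1 M HCl, THF, rt
Reagents that add atoms: water, O
Why: Acid-catalysed acetal hydrolysis releases the C3 ketone while the benzyl ethers are inert to dilute acid, and the β-benzyloxy ketone has no free hydroxyl to dehydrate.

Step 15
Reactants: 23 (5R)-5-(benzyloxy)-7-[4-(benzyloxy)-3-hydroxy-5-methoxyphenyl]-1-[4-(benzyloxy)-3-methoxyphenyl]heptan-3-one
Product: 24 (5R)-7-(3,4-dihydroxy-5-methoxyphenyl)-5-hydroxy-1-(4-hydroxy-3-methoxyphenyl)heptan-3-one
Conditions: H2 (1 atm), 10% Pd/C, EtOAc/MeOH, rt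
Reagents that add atoms: none
Why: Catalytic hydrogenolysis cleaves the two aryl benzyl ethers and the secondary alkyl benzyl ether under neutral conditions that do not reduce the dialkyl ketone and spare the β-hydroxy ketone, so C5 stays R.

## Compound list

1 | 3-(4-hydroxy-3-methoxyphenyl)propanoic acid | COc1cc(CCC(=O)O)ccc1O | starting material
2 | benzyl 3-(4-benzyloxy-3-methoxyphenyl)propanoate | COc1cc(CCC(=O)OCc2ccccc2)ccc1OCc1ccccc1 | intermediate
3 | 3-(4-benzyloxy-3-methoxyphenyl)propanal | COc1cc(CCC=O)ccc1OCc1ccccc1 | intermediate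
4 | 2-[2-(4-benzyloxy-3-methoxyphenyl)ethyl]-1,3-dithiane | COc1cc(CCC2SCCCS2)ccc1OCc1ccccc1 | intermediate
5 | (R)-1,2-epoxy-5-hexene | C=CCC[C@@H]1CO1 | starting material
6 | (2R)-1-{2-[2-(4-benzyloxy-3-methoxyphenyl)ethyl]-1,3-dithian-2-yl}hex-5-en-2-ol | COc1cc(CCC2(SCCCS2)C[C@H](O)CCC=C)ccc1OCc1ccccc1 | intermediate
7 | (R)-2-[2-(benzyloxy)hex-5-en-1-yl]-2-[2-(4-benzyloxy-3-methoxyphenyl)ethyl]-1,3-dithiane | COc1cc(CCC2(SCCCS2)C[C@H](OCc2ccccc2)CCC=C)ccc1OCc1ccccc1 | intermediate
8 | (R)-2-[2-(benzyloxy)hex-5-en-1-yl]-2-[2-(4-benzyloxy-3-methoxyphenyl)ethyl]-1,3-dioxolane | COc1cc(CCC2(OCCO2)C[C@H](OCc2ccccc2)CCC=C)ccc1OCc1ccccc1 | intermediate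
9 | benzyloxyacetyl chloride | O=C(Cl)COCc1ccccc1 | starting material
10 | 2-(benzyloxy)-N-methoxy-N-methylacetamide | CON(C)C(=O)COCc1ccccc1 | intermediate
11 | 1-(benzyloxy)but-3-en-2-one | C=CC(=O)COCc1ccccc1 | intermediate
12 | (3E,7R)-1,7-bis(benzyloxy)-8-{2-[2-(4-benzyloxy-3-methoxyphenyl)ethyl]-1,3-dioxolan-2-yl}oct-3-en-2-one | COc1cc(CCC2(OCCO2)C[C@H](OCc2ccccc2)CC/C=C/C(=O)COCc2ccccc2)ccc1OCc1ccccc1 | intermediate
13 | dimethyl malonate | COC(=O)CC(=O)OC | starting material
14 | dimethyl 2-[(7R)-1,7-bis(benzyloxy)-8-{2-[2-(4-benzyloxy-3-methoxyphenyl)ethyl]-1,3-dioxolan-2-yl}-2-oxooctan-4-yl]propanedioate (Michael adduct) | COc1cc(CCC2(OCCO2)C[C@H](OCc2ccccc2)CCC(CC(=O)COCc2ccccc2)C(C(=O)OC)C(=O)OC)ccc1OCc1ccccc1 | intermediate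
15 | methyl 3-(benzyloxy)-6-[(3R)-3-(benzyloxy)-4-{2-[2-(4-benzyloxy-3-methoxyphenyl)ethyl]-1,3-dioxolan-2-yl}butyl]-2,4-dioxocyclohexane-1-carboxylate | COc1cc(CCC2(OCCO2)C[C@H](OCc2ccccc2)CCC2CC(=O)C(OCc3ccccc3)C(=O)C2C(=O)OC)ccc1OCc1ccccc1 | intermediate
16 | 3-(benzyloxy)-6-[(3R)-3-(benzyloxy)-4-{2-[2-(4-benzyloxy-3-methoxyphenyl)ethyl]-1,3-dioxolan-2-yl}butyl]-2,4-dioxocyclohexane-1-carboxylic acid (keto acid) | COc1cc(CCC2(OCCO2)C[C@H](OCc2ccccc2)CCC2CC(=O)C(OCc3ccccc3)C(=O)C2C(=O)O)ccc1OCc1ccccc1 | intermediate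
17 | 2-(benzyloxy)-5-[(3R)-3-(benzyloxy)-4-{2-[2-(4-benzyloxy-3-methoxyphenyl)ethyl]-1,3-dioxolan-2-yl}butyl]cyclohexane-1,3-dione | COc1cc(CCC2(OCCO2)C[C@H](OCc2ccccc2)CCC2CC(=O)C(OCc3ccccc3)C(=O)C2)ccc1OCc1ccccc1 | intermediate
18 | 2-(benzyloxy)-5-[(3R)-3-(benzyloxy)-4-{2-[2-(4-benzyloxy-3-methoxyphenyl)ethyl]-1,3-dioxolan-2-yl}butyl]-3-methoxycyclohex-2-en-1-one | COc1cc(CCC2(OCCO2)C[C@H](OCc2ccccc2)CCC2CC(OC)=C(OCc3ccccc3)C(=O)C2)ccc1OCc1ccccc1 | intermediate
19 | 2-(benzyloxy)-5-[(3R)-3-(benzyloxy)-4-{2-[2-(4-benzyloxy-3-methoxyphenyl)ethyl]-1,3-dioxolan-2-yl}butyl]-3-methoxy-6-(phenylselanyl)cyclohex-2-en-1-one (selenide) | COc1cc(CCC2(OCCO2)C[C@H](OCc2ccccc2)CCC2CC(OC)=C(OCc3ccccc3)C(=O)C2[Se]c2ccccc2)ccc1OCc1ccccc1 | intermediate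
20 | 2-(benzyloxy)-5-[(3R)-3-(benzyloxy)-4-{2-[2-(4-benzyloxy-3-methoxyphenyl)ethyl]-1,3-dioxolan-2-yl}butyl]-3-methoxy-6-(phenylseleninyl)cyclohex-2-en-1-one (selenoxide) | COc1cc(CCC2(OCCO2)C[C@H](OCc2ccccc2)CCC2CC(OC)=C(OCc3ccccc3)C(=O)C2[Se](=O)c2ccccc2)ccc1OCc1ccccc1 | intermediate
21 | 2-(benzyloxy)-5-[(3R)-3-(benzyloxy)-4-{2-[2-(4-benzyloxy-3-methoxyphenyl)ethyl]-1,3-dioxolan-2-yl}butyl]-3-methoxycyclohexa-2,5-dien-1-one (dienone) | COc1cc(CCC2(OCCO2)C[C@H](OCc2ccccc2)CCC2=CC(=O)C(OCc3ccccc3)=C(OC)C2)ccc1OCc1ccccc1 | intermediate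
22 | 2-(benzyloxy)-5-[(3R)-3-(benzyloxy)-4-{2-[2-(4-benzyloxy-3-methoxyphenyl)ethyl]-1,3-dioxolan-2-yl}butyl]-3-methoxyphenol | COc1cc(CCC2(OCCO2)C[C@H](OCc2ccccc2)CCc2cc(O)c(OCc3ccccc3)c(OC)c2)ccc1OCc1ccccc1 | intermediate
23 | (5R)-5-(benzyloxy)-7-[4-(benzyloxy)-3-hydroxy-5-methoxyphenyl]-1-[4-(benzyloxy)-3-methoxyphenyl]heptan-3-one | COc1cc(CCC(=O)C[C@H](OCc2ccccc2)CCc2cc(O)c(OCc3ccccc3)c(OC)c2)ccc1OCc1ccccc1 | intermediate
24 | (5R)-7-(3,4-dihydroxy-5-methoxyphenyl)-5-hydroxy-1-(4-hydroxy-3-methoxyphenyl)heptan-3-one (CNP0183620.1) | COc1cc(CCC(=O)C[C@H](O)CCc2cc(O)c(O)c(OC)c2)ccc1O | target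

## Step count and risks

Total step count: 15. Longest linear sequence: 13 steps (steps 1–6 and 9–15); steps 7–8 form the short branch to 11.

Steps most likely to fail:

1. Step 10. The enone may be consumed by condensation with itself through its own enolates faster than it takes up malonate, or the sequence may stall after the conjugate addition without Claisen closure. Fallback, from 8 and back at 17: the C4' oxygen is left out of the annulation and introduced afterwards. Cross-metathesis of 8 with methyl vinyl ketone under the conditions of step 9 should give the methyl enone F1. NaOMe and 13 in MeOH should convert it into the Michael adduct F2, which closes through the methyl ketone enolate to the keto ester F3. NaOH followed by warming at pH 5 should pass through the keto acid F4 to the 5-substituted cyclohexane-1,3-dione F5. Diazo transfer with 4-acetamidobenzenesulfonyl azide and Et3N in MeCN should give the 2-diazo-1,3-dione F6. Rh2(OAc)4 in CH2Cl2 with benzyl alcohol should then insert the rhodium carbenoid into the O–H bond and deliver 17.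

2. Step 13. Selenenylation on the face that leaves no syn hydrogen at C1' would block the elimination, and the electron-rich phenol may be over-oxidised by peracid or by the selenium by-products. Fallback, from 18 and back at 22: the lithium enolate of 18 (LiN(i-Pr)2, THF, –78 °C) is trapped with Me3SiCl as the silyl dienol ether F7. Pd(OAc)2 in MeCN (Saegusa–Ito dehydrosilylation) should then give dienone 21, which tautomerises to 22 without any peroxide or selenium reagent.

3. Step 6. The trivalent iodine reagent may oxidise the alkoxy-substituted ring A, or capture by the glycol may be incomplete so that hydrolysis and acetal formation compete. Fallback, from 7 and back at 8: the exchange is split into two operations. Alkylative hydrolysis (MeI, CaCO3, MeCN/H2O, 45 °C) should give the β-benzyloxy ketone F8. Ketalisation with Me3SiOCH2CH2OSiMe3 and catalytic Me3SiOTf in CH2Cl2 at –78 °C, cold enough to avoid β-elimination of benzyl alcohol, should then give 8.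

Further compounds
F1 | step 10 | (3E,7R)-7-(benzyloxy)-8-{2-[2-(4-benzyloxy-3-methoxyphenyl)ethyl]-1,3-dioxolan-2-yl}oct-3-en-2-one | COc1cc(CCC2(OCCO2)C[C@H](OCc2ccccc2)CC/C=C/C(C)=O)ccc1OCc1ccccc1
F2 | step 10 | dimethyl 2-[(7R)-7-(benzyloxy)-8-{2-[2-(4-benzyloxy-3-methoxyphenyl)ethyl]-1,3-dioxolan-2-yl}-2-oxooctan-4-yl]propanedioate | COc1cc(CCC2(OCCO2)C[C@H](OCc2ccccc2)CCC(CC(C)=O)C(C(=O)OC)C(=O)OC)ccc1OCc1ccccc1
F3 | step 10 | methyl 6-[(3R)-3-(benzyloxy)-4-{2-[2-(4-benzyloxy-3-methoxyphenyl)ethyl]-1,3-dioxolan-2-yl}butyl]-2,4-dioxocyclohexane-1-carboxylate | COc1cc(CCC2(OCCO2)C[C@H](OCc2ccccc2)CCC2CC(=O)CC(=O)C2C(=O)OC)ccc1OCc1ccccc1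
F4 | step 10 | 6-[(3R)-3-(benzyloxy)-4-{2-[2-(4-benzyloxy-3-methoxyphenyl)ethyl]-1,3-dioxolan-2-yl}butyl]-2,4-dioxocyclohexane-1-carboxylic acid | COc1cc(CCC2(OCCO2)C[C@H](OCc2ccccc2)CCC2CC(=O)CC(=O)C2C(=O)O)ccc1OCc1ccccc1
F5 | step 10 | 5-[(3R)-3-(benzyloxy)-4-{2-[2-(4-benzyloxy-3-methoxyphenyl)ethyl]-1,3-dioxolan-2-yl}butyl]cyclohexane-1,3-dione | COc1cc(CCC2(OCCO2)C[C@H](OCc2ccccc2)CCC2CC(=O)CC(=O)C2)ccc1OCc1ccccc1
F6 | step 10 | 5-[(3R)-3-(benzyloxy)-4-{2-[2-(4-benzyloxy-3-methoxyphenyl)ethyl]-1,3-dioxolan-2-yl}butyl]-2-diazocyclohexane-1,3-dione | COc1cc(CCC2(OCCO2)C[C@H](OCc2ccccc2)CCC2CC(=O)C(=[N+]=[N-])C(=O)C2)ccc1OCc1ccccc1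
F7 | step 13 | {[6-(benzyloxy)-3-[(3R)-3-(benzyloxy)-4-{2-[2-(4-benzyloxy-3-methoxyphenyl)ethyl]-1,3-dioxolan-2-yl}butyl]-5-methoxycyclohexa-1,5-dien-1-yl]oxy}trimethylsilane | COc1cc(CCC2(OCCO2)C[C@H](OCc2ccccc2)CCC2CC(OC)=C(OCc3ccccc3)C(O[Si](C)(C)C)=C2)ccc1OCc1ccccc1
F8 | step 6 | (5R)-5-(benzyloxy)-1-[4-(benzyloxy)-3-methoxyphenyl]non-8-en-3-one | COc1cc(CCC(=O)C[C@H](OCc2ccccc2)CCC=C)ccc1OCc1ccccc1
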